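## Retrosynthetic overview
1. Calyxin A comes from a single acid-labile protected form (five phenolic MOM ethers, C3-OTBS). Its C6=C7 styrene is cut by a Heck disconnection into a terminal vinyl group and protected 4-iodophenol.
2. The chalcone is cut at the core-aryl–C(=O) bond, giving an aryl bromide (Br/Li exchange) and a cinnamic Weinreb amide (Heck of the same aryl iodide with an acrylamide).
3. The key disconnection is the core-aryl–C5 bond. It is formed by an enantioselective Cu/NHC-catalysed SN2′ allyl–aryl coupling of an (E)-allylic chloride with a 2,6-bis(MOMO)-4-methoxyphenylboronate, which sets C5.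
4. The allylic chloride comes from cross-metathesis, Brown allylation (sets C3) and Heck arylation of allyl alcohol. The boronate comes from resorcinol by Ir C–H borylation, oxidation, methylation and directed ortho-metalation.
5. No ring is formed. All four benzene rings are bought, three as 4-iodophenol and one as resorcinol.

Assumption: locants C1–C7 denote the heptanoid chain (C1 = benzylic CH2, C3 = carbinol carbon, C5 = carbon bearing the core ring, C6=C7 = styrene). Read from the given SMILES, the target is then (3S,5R).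

## Route

Step 1
Reactants: 1 4-iodophenol
Product: 2 1-iodo-4-(methoxymethoxy)benzene
Conditions: MOMCl (1.3 equiv), iPr2NEt (1.5 equiv), CH2Cl2, 0 °C → rt
Reagents that add atoms: chloromethyl methyl ether (MOMCl), COCCl
Why: Williamson-type O-alkylation of the phenol; the MOM acetal withstands bases, organometallics, Pd, Ru and Cu and is removed by acid at the end.

Step 2
Reactants: 2 1-iodo-4-(methoxymethoxy)benzene; 3 allyl alcohol
Product: 4 3-[4-(methoxymethoxy)phenyl]propanal
Conditions: Pd(OAc)2 (2 mol %), Bu4NCl, NaHCO3, DMF, 45 °C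
Reagents that add atoms: none
Why: Jeffery–Heck arylation of an allylic alcohol, in which aryl adds to the terminal carbon, β-hydride elimination toward the carbinol gives the enol, and the enol tautomerises to the aldehyde.

Step 3
Reactants: 4 3-[4-(methoxymethoxy)phenyl]propanal; 5 allylmagnesium bromide
Product: 8 (S)-1-[4-(methoxymethoxy)phenyl]hex-5-en-3-ol, via (+)-B-allyldiisopinocampheylborane 6 (not isolated), via diisopinocampheylborinate of the product 7 (not isolated)
Conditions: (+)-Ipc2BOMe, 5, Et2O, 0 °C → rt; then 4, −78 °C; then 3 M NaOH, 30 % H2O2, rt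
Reagents that add atoms: none
Why: Brown asymmetric allylboration through a closed chair transition state, in which the Ipc groups derived from (−)-α-pinene steer allyl to the Re face of the aldehyde and set C3 as S (typically ≥ 94 % ee).

Step 4
Reactants: 8 (S)-1-[4-(methoxymethoxy)phenyl]hex-5-en-3-ol
Product: 9 (S)-tert-butyl({1-[4-(methoxymethoxy)phenyl]hex-5-en-3-yl}oxy)dimethylsilane
Conditions: TBSCl, imidazole, DMF, rt
Reagents that add atoms: tert-butyldimethylsilyl chloride (TBSCl), CC(C)(C)[Si](C)(C)Cl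
Why: Imidazole-promoted silylation of the secondary alcohol, which leaves C3 untouched and gives an ether that is stable to alkoxide and BuLi but labile to acid.

Step 5
Reactants: 9 (S)-tert-butyl({1-[4-(methoxymethoxy)phenyl]hex-5-en-3-yl}oxy)dimethylsilane; 10 (Z)-1,4-dichlorobut-2-ene
Product: 11 (S,E)-tert-butyl({7-chloro-1-[4-(methoxymethoxy)phenyl]hept-5-en-3-yl}oxy)dimethylsilane
Conditions: Hoveyda–Grubbs II (3 mol %), 10 (3 equiv), CH2Cl2, 40 °C; AgNO3–SiO2 chromatography
Reagents that add atoms: none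
Why: Olefin cross-metathesis of a terminal alkene with excess symmetrical allylic dichloride gives the thermodynamically favoured E allylic chloride (about 9:1, Z isomer removed on silver-doped silica) without touching C3.

Step 6
Reactants: 12 resorcinol
Product: 13 1,3-bis(methoxymethoxy)benzene
Conditions: MOMCl (2.6 equiv), iPr2NEt (3 equiv), CH2Cl2, 0 °C → rt
Reagents that add atoms: chloromethyl methyl ether (MOMCl), COCCl
Why: Double Williamson-type O-alkylation, which installs the two groups that later direct the metalation.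

Step 7
Reactants: 13 1,3-bis(methoxymethoxy)benzene
Product: 14 2-[3,5-bis(methoxymethoxy)phenyl]-4,4,5,5-tetramethyl-1,3,2-dioxaborolane
Conditions: [Ir(OMe)(cod)]2 (1.5 mol %), dtbpy (3 mol %), B2pin2 (1.0 equiv), MTBE, 60 °C
Reagents that add atoms: bis(pinacolato)diboron, CC1(C)OB(OC1(C)C)B1OC(C)(C)C(C)(C)O1
Why: Sterically controlled Ir-catalysed aromatic C–H borylation, selective because C5–H is the only ring C–H without an ortho substituent.

Step 8
Reactants: 14 2-[3,5-bis(methoxymethoxy)phenyl]-4,4,5,5-tetramethyl-1,3,2-dioxaborolane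
Product: 15 3,5-bis(methoxymethoxy)phenol
Conditions: 30 % H2O2, aq NaOH, THF, 0 °C; neutralise to pH 7
Reagents that add atoms: hydrogen peroxide, OO
Why: Oxidative ipso-hydroxylation of the arylboronate (1,2-aryl shift from boron to oxygen) under basic conditions that leave MOM ethers intact.

Step 9
Reactants: 15 3,5-bis(methoxymethoxy)phenol
Product: 16 1-methoxy-3,5-bis(methoxymethoxy)benzene
Conditions: MeI, K2CO3, acetone, reflux
Reagents that add atoms: iodomethane, CI
Why: Williamson ether synthesis on the only free phenol, which fixes the position of the single methyl ether of the target.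

Step 10
Reactants: 16 1-methoxy-3,5-bis(methoxymethoxy)benzene
Product: 19 2-[4-methoxy-2,6-bis(methoxymethoxy)phenyl]-4,4,5,5-tetramethyl-1,3,2-dioxaborolane, via 4-methoxy-2,6-bis(methoxymethoxy)phenyllithium 17 (not isolated), via lithium aryl(isopropoxy)pinacolborate 18 (not isolated)
Conditions: n-BuLi (1.1 equiv), THF, 0 °C, 1 h; iPrOBpin, −78 °C → rt; H2O
Reagents that add atoms: 2-isopropoxy-4,4,5,5-tetramethyl-1,3,2-dioxaborolane, CC(C)OB1OC(C)(C)C(C)(C)O1
Why: Directed ortho-metalation, in which the C–H flanked by two chelating OMOM groups is lithiated in preference to those flanked by OMe and OMOM, followed by borate formation and loss of isopropoxide.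

Step 11
Reactants: 11 (S,E)-tert-butyl({7-chloro-1-[4-(methoxymethoxy)phenyl]hept-5-en-3-yl}oxy)dimethylsilane; 19 2-[4-methoxy-2,6-bis(methoxymethoxy)phenyl]-4,4,5,5-tetramethyl-1,3,2-dioxaborolane
Product: 20 (3S,5R)-3-(tert-butyldimethylsilyloxy)-5-[4-methoxy-2,6-bis(methoxymethoxy)phenyl]-1-[4-(methoxymethoxy)phenyl]hept-6-ene
Conditions: 19 (1.5 equiv) + KOtBu (1.5 equiv), THF, 0 °C, 15 min; then CuCl (5 mol %), L*·H (5.5 mol %), 11, −15 → 22 °C. L* is a trans-4,5-diphenylimidazolin-2-ylidene with N1 = 2-sulfonatophenyl and N3 = 3,5-di-tert-butylphenyl, used as the antipode that gives (3S,5R)-20; both antipodes are equally accessible.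
Reagents that add atoms: none
Why: Proposed new method: KOtBu turns 19 into a borate that passes its electron-rich aryl group to (NHC)Cu–OtBu; the aryl–Cu(I) species binds the E-alkene of 11 anti to chloride, oxidative addition at C5 gives a σ-allyl Cu(III) that reductively eliminates faster than it isomerises (hence branched, SN2′); the new C1-symmetric sulfonate-tethered NHC has no ortho substituents on its second N-aryl group, which leaves room for the two ortho OMOM groups, and its K+–sulfonate bridge to the leaving chloride fixes the alkene face, so the ligand antipode that delivers aryl to the Re face of C5 sets 5R independently of the remote C3 centre; the closest known reaction type is the NHC–Cu-catalysed SN2′-selective allyl–aryl coupling of arylboronic esters with allylic chlorides or phosphates (enantioselective only for unhindered or mono-ortho-substituted aryls), not shown for a di-ortho-alkoxy aryl donor or for catalyst-controlled diastereoselection on such a chain.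

Step 12
Reactants: 20 (3S,5R)-3-(tert-butyldimethylsilyloxy)-5-[4-methoxy-2,6-bis(methoxymethoxy)phenyl]-1-[4-(methoxymethoxy)phenyl]hept-6-ene
Product: 21 (3S,5R)-5-[3-bromo-4-methoxy-2,6-bis(methoxymethoxy)phenyl]-3-(tert-butyldimethylsilyloxy)-1-[4-(methoxymethoxy)phenyl]hept-6-ene
Conditions: NBS (1.0 equiv), CH2Cl2, −78 → −20 °C, dark
Reagents that add atoms: N-bromosuccinimide, O=C1CCC(=O)N1Br
Why: Electrophilic aromatic bromination, in which the trialkoxy ring is by far the most nucleophilic π system, its two free positions are equivalent, and one equivalent of NBS at low temperature stops at the monobromide without touching the terminal alkene.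

Step 13
Reactants: 2 1-iodo-4-(methoxymethoxy)benzene; 22 N-methoxy-N-methylacrylamide
Product: 23 (E)-N-methoxy-3-[4-(methoxymethoxy)phenyl]-N-methylprop-2-enamide
Conditions: Pd(OAc)2 (2 mol %), P(o-tol)3 (6 mol %), NaOAc, DMF, 100 °C
Reagents that add atoms: none
Why: Mizoroki–Heck arylation of an electron-poor terminal alkene, which is β-selective and gives only the E isomer.

Step 14
Reactants: 21 (3S,5R)-5-[3-bromo-4-methoxy-2,6-bis(methoxymethoxy)phenyl]-3-(tert-butyldimethylsilyloxy)-1-[4-(methoxymethoxy)phenyl]hept-6-ene; 23 (E)-N-methoxy-3-[4-(methoxymethoxy)phenyl]-N-methylprop-2-enamide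
Product: 26 (E)-1-{3-[(3R,5S)-5-(tert-butyldimethylsilyloxy)-7-[4-(methoxymethoxy)phenyl]hept-1-en-3-yl]-6-methoxy-2,4-bis(methoxymethoxy)phenyl}-3-[4-(methoxymethoxy)phenyl]prop-2-en-1-one, via aryllithium from Br/Li exchange 24 (not isolated), via lithium hemiaminal adduct 25 (not isolated)
Conditions: n-BuLi (1.05 equiv), THF, −78 °C, 10 min; 23 (1.3 equiv), −78 → −20 °C; H2O
Reagents that add atoms: none
Why: Bromine–lithium exchange followed by Weinreb ketone synthesis, in which exchange at −78 °C outruns deprotonation of C5–H (still only allyl/benzyl-activated at this stage, so C5 is kept), the hard aryllithium adds 1,2, and adduct 25 holds until the quench so no over-addition occurs.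

Step 15
Reactants: 26 (E)-1-{3-[(3R,5S)-5-(tert-butyldimethylsilyloxy)-7-[4-(methoxymethoxy)phenyl]hept-1-en-3-yl]-6-methoxy-2,4-bis(methoxymethoxy)phenyl}-3-[4-(methoxymethoxy)phenyl]prop-2-en-1-one; 2 1-iodo-4-(methoxymethoxy)benzene
Product: 27 (E)-1-{3-[(1E,3R,5S)-5-(tert-butyldimethylsilyloxy)-1,7-bis[4-(methoxymethoxy)phenyl]hept-1-en-3-yl]-6-methoxy-2,4-bis(methoxymethoxy)phenyl}-3-[4-(methoxymethoxy)phenyl]prop-2-en-1-one (penta-MOM, TBS-protected calyxin A)
Conditions: Pd(OAc)2 (5 mol %), P(o-tol)3 (10 mol %), Ag2CO3 (0.6 equiv), 2 (1.2 equiv), MeCN, 70 °C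
Reagents that add atoms: none
Why: Mizoroki–Heck arylation under cationic (silver) conditions, in which aryl adds to the terminal carbon of the only monosubstituted alkene, syn β-hydride elimination of a benzylic C7–H gives the conjugated E styrene, and silver suppresses the Pd–H re-addition that could move the alkene toward C5.

Step 16
Reactants: 27 penta-MOM, TBS-protected calyxin A
Product: 28 calyxin A, (E)-1-{2,4-dihydroxy-3-[(1E,3R,5S)-5-hydroxy-1,7-bis(4-hydroxyphenyl)hept-1-en-3-yl]-6-methoxyphenyl}-3-(4-hydroxyphenyl)prop-2-en-1-one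
Conditions: HCl (1.25 M in MeOH), 0 °C → rt, Ar, dark; NaHCO3 work-up
Reagents that add atoms: none
Why: Acid-catalysed methanolysis of acetals and silyl ether (global deprotection), as used for MOM-protected 2′-hydroxychalcones; dilute acid at or below room temperature protonates the styrene and closes the flavanone only slowly, and no stereocentre takes part.

## Compound list
1 | 4-iodophenol | Oc1ccc(I)cc1 | starting material
2 | 1-iodo-4-(methoxymethoxy)benzene | COCOc1ccc(I)cc1 | intermediate
3 | allyl alcohol | C=CCO | starting material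
4 | 3-[4-(methoxymethoxy)phenyl]propanal | COCOc1ccc(CCC=O)cc1 | intermediate
5 | allylmagnesium bromide | C=CC[Mg]Br | starting material
6 | (+)-B-allyldiisopinocampheylborane (not isolated) | C=CCB([C@H]1C[C@H]2C[C@@H]([C@@H]1C)C2(C)C)[C@H]1C[C@H]2C[C@@H]([C@@H]1C)C2(C)C | intermediate
7 | (S)-1-[4-(methoxymethoxy)phenyl]hex-5-en-3-yl diisopinocampheylborinate (not isolated) | C=CC[C@@H](OB([C@H]1C[C@H]2C[C@@H]([C@@H]1C)C2(C)C)[C@H]1C[C@H]2C[C@@H]([C@@H]1C)C2(C)C)CCc1ccc(OCOC)cc1 | intermediate
8 | (S)-1-[4-(methoxymethoxy)phenyl]hex-5-en-3-ol | C=CC[C@@H](O)CCc1ccc(OCOC)cc1 | intermediate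
9 | (S)-tert-butyl({1-[4-(methoxymethoxy)phenyl]hex-5-en-3-yl}oxy)dimethylsilane | C=CC[C@@H](O[Si](C)(C)C(C)(C)C)CCc1ccc(OCOC)cc1 | intermediate
10 | (Z)-1,4-dichlorobut-2-ene | ClC/C=C\CCl | starting material
11 | (S,E)-tert-butyl({7-chloro-1-[4-(methoxymethoxy)phenyl]hept-5-en-3-yl}oxy)dimethylsilane | ClC/C=C/C[C@@H](O[Si](C)(C)C(C)(C)C)CCc1ccc(OCOC)cc1 | intermediate
12 | resorcinol | Oc1cccc(O)c1 | starting material
13 | 1,3-bis(methoxymethoxy)benzene | COCOc1cccc(OCOC)c1 | intermediate
14 | 2-[3,5-bis(methoxymethoxy)phenyl]-4,4,5,5-tetramethyl-1,3,2-dioxaborolane | COCOc1cc(OCOC)cc(B2OC(C)(C)C(C)(C)O2)c1 | intermediate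
15 | 3,5-bis(methoxymethoxy)phenol | COCOc1cc(O)cc(OCOC)c1 | intermediate
16 | 1-methoxy-3,5-bis(methoxymethoxy)benzene | COCOc1cc(OC)cc(OCOC)c1 | intermediate
17 | 4-methoxy-2,6-bis(methoxymethoxy)phenyllithium (not isolated) | [Li]c1c(OCOC)cc(OC)cc1OCOC | intermediate
18 | lithium [4-methoxy-2,6-bis(methoxymethoxy)phenyl](isopropoxy)pinacolborate (not isolated) | [Li+].CC(C)O[B-]1(OC(C)(C)C(C)(C)O1)c1c(OCOC)cc(OC)cc1OCOC | intermediate
19 | 2-[4-methoxy-2,6-bis(methoxymethoxy)phenyl]-4,4,5,5-tetramethyl-1,3,2-dioxaborolane | COCOc1cc(OC)cc(OCOC)c1B2OC(C)(C)C(C)(C)O2 | intermediate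
20 | (3S,5R)-3-(tert-butyldimethylsilyloxy)-5-[4-methoxy-2,6-bis(methoxymethoxy)phenyl]-1-[4-(methoxymethoxy)phenyl]hept-6-ene | COCOc1cc(OC)cc(OCOC)c1[C@@H](C=C)C[C@@H](O[Si](C)(C)C(C)(C)C)CCc2ccc(OCOC)cc2 | intermediate
21 | (3S,5R)-5-[3-bromo-4-methoxy-2,6-bis(methoxymethoxy)phenyl]-3-(tert-butyldimethylsilyloxy)-1-[4-(methoxymethoxy)phenyl]hept-6-ene | COCOc1cc(OC)c(Br)c(OCOC)c1[C@@H](C=C)C[C@@H](O[Si](C)(C)C(C)(C)C)CCc2ccc(OCOC)cc2 | intermediate
22 | N-methoxy-N-methylacrylamide | C=CC(=O)N(C)OC | starting material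
23 | (E)-N-methoxy-3-[4-(methoxymethoxy)phenyl]-N-methylprop-2-enamide | CON(C)C(=O)/C=C/c1ccc(OCOC)cc1 | intermediate
24 | aryllithium from 21, Li in place of Br (not isolated) | [Li]c1c(OC)cc(OCOC)c([C@@H](C=C)C[C@@H](O[Si](C)(C)C(C)(C)C)CCc2ccc(OCOC)cc2)c1OCOC | intermediate
25 | lithium hemiaminal adduct of 24 and 23, new carbinol centre undefined (not isolated) | [Li]OC(/C=C/c1ccc(OCOC)cc1)(N(C)OC)c1c(OC)cc(OCOC)c([C@@H](C=C)C[C@@H](O[Si](C)(C)C(C)(C)C)CCc2ccc(OCOC)cc2)c1OCOC | intermediate
26 | (E)-1-{3-[(3R,5S)-5-(tert-butyldimethylsilyloxy)-7-[4-(methoxymethoxy)phenyl]hept-1-en-3-yl]-6-methoxy-2,4-bis(methoxymethoxy)phenyl}-3-[4-(methoxymethoxy)phenyl]prop-2-en-1-one | COCOc1cc(OC)c(C(=O)/C=C/c2ccc(OCOC)cc2)c(OCOC)c1[C@@H](C=C)C[C@@H](O[Si](C)(C)C(C)(C)C)CCc3ccc(OCOC)cc3 | intermediate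
27 | penta-MOM, TBS-protected calyxin A | COCOc1cc(OC)c(C(=O)/C=C/c2ccc(OCOC)cc2)c(OCOC)c1[C@@H](/C=C/c3ccc(OCOC)cc3)C[C@@H](O[Si](C)(C)C(C)(C)C)CCc4ccc(OCOC)cc4 | intermediate
28 | calyxin A | COc1cc(O)c([C@@H](/C=C/c2ccc(O)cc2)C[C@@H](O)CCc2ccc(O)cc2)c(O)c1C(=O)/C=C/c1ccc(O)cc1 | target

## Step count
- Total steps: 16.
- Longest linear sequence: 10 (steps 1, 2, 3, 4, 5, 11, 12, 14, 15, 16).
- The branch from resorcinol (steps 6–10, then 11, 12, 14, 15, 16) is equally long.

## Steps most likely to fail

**Step 11 (the proposed new coupling).** The di-ortho-substituted aryl group may transmetalate or reductively eliminate slowly. That would give the linear SN2 product, protodeboronation of 19, or a poor 5R:5S ratio.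

The fallback uses known chemistry and is stereospecific instead of catalyst-controlled. It sets out from 9 and 16 and comes back at 20. Cross-metathesis of 9 with bought (R)-but-3-en-2-ol (Hoveyda–Grubbs II) gives (2R,3E,6S)-6-(tert-butyldimethylsilyloxy)-8-[4-(methoxymethoxy)phenyl]oct-3-en-2-ol F1. This is esterified with picolinic acid (DCC, DMAP) to the corresponding picolinate F2. Compound 16 is lithiated to 17 as in step 10 and transmetalated with MgBr2·OEt2 to 4-methoxy-2,6-bis(methoxymethoxy)phenylmagnesium bromide F3. In the presence of CuBr·SMe2, F3 displaces the chelating picolinate anti-SN2′ with 1,3-chirality transfer (R carbinol, E alkene → 5R). The product is the (3S,5R,6E)-oct-6-ene (propenyl) analogue of 20 F4. Ethenolysis (Hoveyda–Grubbs II, ethylene) trims the propenyl group to vinyl and gives 20.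

**Step 14 (acylation).** The hindered aryllithium 24 may add sluggishly or in a 1,4 sense to the conjugated Weinreb amide, or may be quenched by proton transfer.

The fallback moves the disconnection to the chalcone Cα=Cβ bond. It sets out from 21 and 2 and comes back at 26. Aryllithium 24, made from 21 as in step 14, is trapped with the small electrophile N-methoxy-N-methylacetamide to give the methyl ketone (acetyl in place of the cinnamoyl group of 26) F5. Compound 2 is converted with iPrMgCl·LiCl into 4-(methoxymethoxy)phenylmagnesium chloride F6 and formylated with DMF to 4-(methoxymethoxy)benzaldehyde F7. Claisen–Schmidt condensation of F5 with F7 (KOH, EtOH, rt) gives 26.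

**Step 15 (late Heck).** β-Hydride elimination toward C5 would move the alkene and destroy the C5 stereocentre. Arylation of the enone could also compete.

The fallback makes the styrene by metathesis, so no Pd–H is involved. It sets out from 26 and 2 and comes back at 27. Compound 2 is vinylated (potassium vinyltrifluoroborate, PdCl2(dppf), Cs2CO3, THF/H2O) to 1-ethenyl-4-(methoxymethoxy)benzene F8. Cross-metathesis of 26 with excess F8 (Hoveyda–Grubbs II, CH2Cl2, 40 °C) gives the E styrene 27, and the 1,2-disubstituted chalcone alkene stays inert.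

## Further compounds
F1 | step 11 | (2R,3E,6S)-6-(tert-butyldimethylsilyloxy)-8-[4-(methoxymethoxy)phenyl]oct-3-en-2-ol | C[C@@H](O)/C=C/C[C@@H](O[Si](C)(C)C(C)(C)C)CCc1ccc(OCOC)cc1
F2 | step 11 | (2R,3E,6S)-6-(tert-butyldimethylsilyloxy)-8-[4-(methoxymethoxy)phenyl]oct-3-en-2-yl picolinate | C[C@@H](OC(=O)c1ccccn1)/C=C/C[C@@H](O[Si](C)(C)C(C)(C)C)CCc1ccc(OCOC)cc1
F3 | step 11 | 4-methoxy-2,6-bis(methoxymethoxy)phenylmagnesium bromide | COCOc1cc(OC)cc(OCOC)c1[Mg]Br
F4 | step 11 | (3S,5R,6E)-3-(tert-butyldimethylsilyloxy)-5-[4-methoxy-2,6-bis(methoxymethoxy)phenyl]-1-[4-(methoxymethoxy)phenyl]oct-6-ene | COCOc1cc(OC)cc(OCOC)c1[C@@H](/C=C/C)C[C@@H](O[Si](C)(C)C(C)(C)C)CCc2ccc(OCOC)cc2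
F5 | step 14 | 1-{3-[(3R,5S)-5-(tert-butyldimethylsilyloxy)-7-[4-(methoxymethoxy)phenyl]hept-1-en-3-yl]-6-methoxy-2,4-bis(methoxymethoxy)phenyl}ethan-1-one | COCOc1cc(OC)c(C(C)=O)c(OCOC)c1[C@@H](C=C)C[C@@H](O[Si](C)(C)C(C)(C)C)CCc2ccc(OCOC)cc2
F6 | step 14 | 4-(methoxymethoxy)phenylmagnesium chloride | COCOc1ccc([Mg]Cl)cc1
F7 | step 14 | 4-(methoxymethoxy)benzaldehyde | COCOc1ccc(C=O)cc1
F8 | step 15 | 1-ethenyl-4-(methoxymethoxy)benzene | C=Cc1ccc(OCOC)cc1
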